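In a one-step world, starting material and reagent go one for one on free catalyst, at a rate proportional to all three, and the fractions left then say how much catalyst work has been done. Let a and b be the fractions left of starting material and reagent, and A and B their charges.

| flask | starting material | reagent | free catalyst | temperature | remark | time |
|---|---|---|---|---|---|---|
| spring | 20 mM | 14 mM | 0.12 mM | 110 °C | the very flask that is asked about, followed so far |  |
| noon | 20 mM | 14 mM | 0.12 mM | 95 °C | run made earlier |  |
| flask | 20 mM | 14.0 mM | 0.12 mM | 110 °C |  | 2.5 h |

- spring (time / min: target / %): 25.0: 31.9; 50.0: 34.6; 60.0: 33.7; 90.0: 34.5
- noon (time / min: target / %): 50.0: 37.2; 120: 38.7; 180: 40.3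

(standard deviation of a reading: 0.5 percentage points)

- maple: at 2.5 h raise the temperature by 15 K, then wait 80 min
- alder: at 2.5 h add free catalyst, 100% of the amount charged, then wait 80 min
- birch: at 2.5 h take out 90% of the target then present, then wait 80 min
- larch: change nothing and wait 80 min more
- cedar: at 2.5 h add reagent, 50.0% of the amount charged, then wait 80 min

- what is taken out of target is counted as made
- the numbers in the tables scatter with a standard deviation of 0.5 percentage points
- additions bring no volume worth counting

* target, in percent of the starting material first charged, at 2.5 h
* which option adds most target ("none" when 2 percentage points or less is all one gets) (maple / alder / birch / larch / cedar / none)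
* target present, with what was taken out counted in, in percent of the starting material first charged, after alder
* target present, with what was taken out counted in, in percent of the starting material first charged, after larch

I reckoned D = ln(a/b)/(A − B). Reagent is the limiting reagent, and target y leaves a = 1 − y and b = 1 − yA/B. The spring reading of 34.5% at 90.0 min gave D = 0.0426 mM⁻¹. This is the catalyst dose, rate constant times free catalyst summed over time, and it is tied to one catalyst charge and temperature.

The spring readings from 50.0 min on lay between 33.7% and 34.6%, so I expected the flask to stand there at 2.5 h and waiting to add little. If the catalyst had stopped working, alder's equal charge should deliver D again, so a/b must reach 1.67, which is target 48.3%.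

The forecast said 34.6% now, alder as best, 47% after alder and 35% after larch, with the words “Fresh catalyst should give a second, smaller burst”. My alder figure stood slightly higher.

The flask gave 36.6%, then 43.8% after alder and 37.4% after larch, and the best option was alder, adding 7.2 percentage points.

    2 free catalyst → spent catalyst (k = 573 L mol⁻¹ s⁻¹, Ea = 44.0 kJ mol⁻¹)
    starting material + reagent + free catalyst ⇌ free catalyst + target (K = 192 L mol⁻¹, k = 9670 L² mol⁻² s⁻¹, Ea = 30.0 kJ mol⁻¹, ΔH = −36.0 kJ mol⁻¹)
    (constants at 110 °C)

Alder's 43.8% fell below my 48.3%. The step runs both ways, with its equilibrium constant times the starting-material charge at 3.8. Put through the same formula, the flask's 36.6% and 43.8% give the fresh catalyst a net dose of 0.0204 mM⁻¹, about half of the D read from spring. In this flask D is a net figure, and the second dose came to less than the first.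

On a neighbour flask with 56 mM of reagent, the other charges and the time held, D gives b/a = 4.64, which is target 85.0%. The computed neighbour flask gave 84.0%.

Readings and results were generated by integration with made-up constants, and the scatter is random.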